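**Retrosynthetic overview**

1. Numbering: C1 lactone carbonyl, C2 CH2, C3 peroxy CH, C4 lactone-oxygen carbon, C5 ring CH2, C6 peroxy quaternary carbon. The plan rests on one feature of the cis-fused 1,2-dioxane/γ-lactone bicycle: C6 is a ketone-level carbon on the peroxide oxygen, and C4 is a tertiary oxygen-bearing carbon γ to C1, linked to C6 through C5. C6 can therefore act as a peroxycarbenium electrophile and C4 as a cation caught by the C1 carboxyl.
2. Key disconnections: C5–C6 and C4–O(lactone), both made in one cationic cascade from an open-chain mixed peroxyketal. The 1,2-dioxane ring closes first and the γ-lactone ring second, in the same step.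
3. The peroxyketal is cut at the C6–O(peroxide) bond into an (R)-allylic hydroperoxide (C1–C5) and the methyl enol ether of 12-phenyldodecan-2-one.
4. The hydroperoxide comes from 4-methylpent-3-enoic acid (methyl ester, Schenck ene reaction, resolution). The enol ether comes from 11-phenylundecanoic acid and MeLi (methyl ketone, dimethyl ketal, loss of methanol).

Key step: step 8

Remark: 4-methylpent-3-enoic acid and 11-phenylundecanoic acid are taken as catalogue compounds.
Remark: step 6 is expected to give 11 together with some internal (2-ene) enol ether; all isomers add the hydroperoxide at the same carbon in step 7, so the mixture is used as it is.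
Remark: 12 is formed as both epimers at the ketal carbon; this carbon becomes planar in step 8, so the mixture is used.

**Route**

Step 1
Reactants: 1 4-methylpent-3-enoic acid
Product: 2 methyl 4-methylpent-3-enoate
Conditions: TMSCHN2 (1.2 equiv), toluene/MeOH, 0 °C → rt
Reagents that add atoms: trimethylsilyldiazomethane, C[Si](C)(C)C=[N+]=[N-]
Why: O-methylation of a carboxylic acid by a diazoalkane (esterification under neutral conditions), chosen because acid catalysis would lactonise this β,γ-unsaturated acid through its tertiary C4 cation or move the alkene into conjugation.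

Step 2
Reactants: 2 methyl 4-methylpent-3-enoate
Product: 3 rac-methyl 3-hydroperoxy-4-methylpent-4-enoate
Conditions: O2, hν (visible), 5,10,15,20-tetraphenylporphyrin (cat.), CH2Cl2, 0 °C; chromatography on SiO2
Reagents that add atoms: dioxygen, O=O
Why: Schenck ene reaction: singlet oxygen adds to C3 while a hydrogen is taken from a C4 methyl group and the alkene shifts to C4=C5, which gives 3 as a racemate at C3; abstraction of an activated C2 hydrogen gives the conjugated tertiary hydroperoxide as a regioisomer (possibly the larger share), which is removed by chromatography.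

Step 3
Reactants: 3 rac-methyl 3-hydroperoxy-4-methylpent-4-enoate
Product: 4 methyl (R)-3-hydroperoxy-4-methylpent-4-enoate
Conditions: preparative HPLC on cellulose tris(3,5-dimethylphenylcarbamate), hexane/i-PrOH, rt
Reagents that add atoms: none
Why: Chromatographic resolution of enantiomers on a polysaccharide carbamate phase, a method in routine use for secondary hydroperoxides; no bond is made, the C3 configuration is selected, and the (R) fraction is to be identified by PPh3 reduction of a sample to the known methyl 3-hydroxy-4-methylpent-4-enoate, a reduction that keeps the descriptor.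

Step 4
Reactants: 5 11-phenylundecanoic acid; 6 methyllithium
Product: 9 12-phenyldodecan-2-one, via lithium 11-phenylundecanoate 7 (not isolated), via dilithium 12-phenyldodecane-2,2-diolate 8 (not isolated)
Conditions: MeLi (2.2 equiv), Et2O, 0 °C → rt; inverse quench into cold 1 M HCl
Reagents that add atoms: methyllithium 6, [Li]C
Why: Addition of an organolithium to a lithium carboxylate: the dilithium gem-diolate 8 cannot take up a second methyl group and collapses to the methyl ketone only on aqueous work-up.

Step 5
Reactants: 9 12-phenyldodecan-2-one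
Product: 10 2,2-dimethoxy-12-phenyldodecane
Conditions: HC(OMe)3, MeOH, TsOH·H2O (cat.), rt; then Et3N
Reagents that add atoms: trimethyl orthoformate, COC(OC)OC; methanol, CO
Why: Acid-catalysed ketalisation driven by trimethyl orthoformate as water scavenger; the saturated chain and the phenyl ring are inert.

Step 6
Reactants: 10 2,2-dimethoxy-12-phenyldodecane
Product: 11 2-methoxy-12-phenyldodec-1-ene
Conditions: TMSOTf (1.1 equiv), i-Pr2NEt (1.3 equiv), CH2Cl2, −20 °C → rt
Reagents that add atoms: none
Why: TMSOTf/amine-mediated elimination of methanol from a dimethyl ketal to the enol ether; the amine keeps the medium non-acidic so that the acid-labile enol ether survives.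

Step 7
Reactants: 4 methyl (R)-3-hydroperoxy-4-methylpent-4-enoate; 11 2-methoxy-12-phenyldodec-1-ene
Product: 12 methyl (3R)-3-[(2-methoxy-12-phenyldodecan-2-yl)peroxy]-4-methylpent-4-enoate
Conditions: pyridinium p-toluenesulfonate (cat.), CH2Cl2, 0 °C → rt; chromatography on Et3N-deactivated SiO2
Reagents that add atoms: none
Why: Acid-catalysed Markovnikov addition of a hydroperoxide O–H across an enol ether (the reaction used to mask hydroperoxides as 2-methoxyprop-2-yl perketals), run with a weak acid so that the allylic hydroperoxide is not cleaved; C3 is untouched and the new ketal carbon forms as both epimers.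

Step 8
Reactants: 12 methyl (3R)-3-[(2-methoxy-12-phenyldodecan-2-yl)peroxy]-4-methylpent-4-enoate
Product: 15 (3S,4aR,7aR)-3,4a-dimethyl-3-(10-phenyldecyl)-4,4a,7,7a-tetrahydrofuro[3,2-c][1,2]dioxin-6(3H)-one, via peroxycarbenium ion 13 (not isolated), via O-methyl lactonium ion 14 (not isolated)
Conditions: SnCl4 (1.2 equiv), CH2Cl2, −78 → −40 °C; aq. NaHCO3; chromatography to remove the C6 epimer
Reagents that add atoms: none
Why: Proposed new method: SnCl4 abstracts the ketal methoxide of 12 to give peroxycarbenium ion 13, whose C6 is attacked by the terminal CH2 (C5) of the isopropenyl group through a chair-like six-membered transition state, and the positive charge building at tertiary C4 is taken up by the carbonyl oxygen of the ester arm on C3 to give lactonium ion 14, which loses its O-methyl group to chloride (or on aqueous work-up) to leave lactone 15. The closest known reaction types are the Lewis-acid cyclisation of alkenyl monoperoxyketals through peroxycarbenium ions, which ends by halide capture, and Prins cyclisations ended by a carboxyl group; what has not been shown is their union on a secondary allylic peroxide. The 1,2-dioxane closes 6-endo with respect to the alkene (both alkene carbons become ring atoms), and the γ-lactone closes by 5-exo capture of the C4 cation, C5 staying outside the new ring. C4 is set by the resolved C3 centre, because the arm on C3 sits equatorial on the chair and reaches C4 only from its own face, which gives the cis ring fusion (C3 R leads to C4 R); C6 is set only by which of methyl and 10-phenyldecyl takes the axial site in the chair, a weak preference, so the (6R) epimer is expected beside 15 and is removed by chromatography. The step needs ionisation of the tertiary α-methoxy C6–O bond in preference to the secondary allylic C3–O and the O–O bonds, which the far greater stability of the ketal-derived cation and the low temperature should secure, and it needs Markovnikov attack through C5, which the 1,1-disubstituted alkene secures.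

**Compound list**

1 | 4-methylpent-3-enoic acid | CC(C)=CCC(=O)O | starting material
2 | methyl 4-methylpent-3-enoate | COC(=O)CC=C(C)C | intermediate
3 | rac-methyl 3-hydroperoxy-4-methylpent-4-enoate | COC(=O)CC(OO)C(C)=C | intermediate
4 | methyl (R)-3-hydroperoxy-4-methylpent-4-enoate | COC(=O)C[C@@H](OO)C(C)=C | intermediate
5 | 11-phenylundecanoic acid | OC(=O)CCCCCCCCCCc1ccccc1 | starting material
6 | methyllithium | [Li]C | starting material
7 | lithium 11-phenylundecanoate (not isolated) | [Li+].[O-]C(=O)CCCCCCCCCCc1ccccc1 | intermediate
8 | dilithium 12-phenyldodecane-2,2-diolate (not isolated) | [Li+].[Li+].CC([O-])([O-])CCCCCCCCCCc1ccccc1 | intermediate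
9 | 12-phenyldodecan-2-one | CC(=O)CCCCCCCCCCc1ccccc1 | intermediate
10 | 2,2-dimethoxy-12-phenyldodecane | COC(C)(OC)CCCCCCCCCCc1ccccc1 | intermediate
11 | 2-methoxy-12-phenyldodec-1-ene | C=C(OC)CCCCCCCCCCc1ccccc1 | intermediate
12 | methyl (3R)-3-[(2-methoxy-12-phenyldodecan-2-yl)peroxy]-4-methylpent-4-enoate (both epimers at the ketal carbon) | COC(=O)C[C@@H](OOC(C)(OC)CCCCCCCCCCc1ccccc1)C(C)=C | intermediate
13 | peroxycarbenium ion, 2-{[(3R)-1-methoxy-4-methyl-1-oxopent-4-en-3-yl]peroxy}-12-phenyldodecan-2-ylium (not isolated) | COC(=O)C[C@@H](OO[C+](C)CCCCCCCCCCc1ccccc1)C(C)=C | intermediate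
14 | O-methyl lactonium ion, the 6-methoxy-6-ylium form of 15 (not isolated) | C[C@]1(CCCCCCCCCCc2ccccc2)C[C@@]2(C)O[C+](OC)C[C@H]2OO1 | intermediate
15 | (3S,4aR,7aR)-3,4a-dimethyl-3-(10-phenyldecyl)-4,4a,7,7a-tetrahydrofuro[3,2-c][1,2]dioxin-6(3H)-one (C3 R, C4 R, C6 S in the numbering of the overview) | C[C@]1(CCCCCCCCCCc2ccccc2)C[C@@]2(C)OC(=O)C[C@H]2OO1 | target

**Step count**

Total: 8 steps. Longest linear sequence: 5 steps (1, 2, 3, 7, 8 or 4, 5, 6, 7, 8).

**Steps most likely to fail**

Step 8 (carries the label Proposed new method). The Lewis acid may cleave the O–O bond or the allylic C3–O bond before the C5–C6 bond forms. The C4 cation may be taken by chloride or lose a proton instead of being caught by the ester. Control at C6 may be poor. Fallback in known chemistry, setting out from 12 and coming back at 15: the cyclisation is run in its established halide-terminated form with TiCl4 in CH2Cl2 at −78 °C, which should give methyl 2-[(3R)-4-chloro-4,6-dimethyl-6-(10-phenyldecyl)-1,2-dioxan-3-yl]acetate F1 as a mixture at C4 and C6. The tertiary chloride is then ionised with AgOTf in CH2Cl2 at 0 °C in a separate step, where the neighbouring ester should close the cis-fused lactone with loss of its O-methyl group (silver-assisted lactonisation of a γ-halo ester). 15 is then separated from its C6 epimer.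

Step 2. Hydrogen abstraction from the carbonyl-activated C2 methylene, on the more crowded side of the alkene, may outrun abstraction from the geminal methyl groups and leave little of the secondary hydroperoxide. Fallback, setting out from 2 and coming back at 12, with the ene reaction moved to the alcohol oxidation level where no carbonyl activates C2:
- LiAlH4 (Et2O, 0 °C) reduces 2 to 4-methylpent-3-en-1-ol F2.
- TBSCl/imidazole (DMF) gives tert-butyl(dimethyl)[(4-methylpent-3-en-1-yl)oxy]silane F3.
- The Schenck ene reaction (O2, hν, tetraphenylporphyrin, CH2Cl2) should give rac-tert-butyl[(3-hydroperoxy-4-methylpent-4-en-1-yl)oxy]dimethylsilane F4 in about statistical proportion with its tertiary isomer.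
- Resolution on the chiral phase of step 3 gives tert-butyl{[(3R)-3-hydroperoxy-4-methylpent-4-en-1-yl]oxy}dimethylsilane F5.
- Addition to 11 (pyridinium p-toluenesulfonate, CH2Cl2) gives tert-butyl{[(3R)-3-[(2-methoxy-12-phenyldodecan-2-yl)peroxy]-4-methylpent-4-en-1-yl]oxy}dimethylsilane F6.
- Bu4NF (THF, 0 °C) frees (3R)-3-[(2-methoxy-12-phenyldodecan-2-yl)peroxy]-4-methylpent-4-en-1-ol F7.
- TEMPO (cat.)/PhI(OAc)2 in MeCN/aq. NaHCO3 oxidises it to (3R)-3-[(2-methoxy-12-phenyldodecan-2-yl)peroxy]-4-methylpent-4-enoic acid F8.
- TMSCHN2 (toluene/MeOH) returns to 12.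

Step 3. The enantiomers may not separate well enough on a preparative scale, or the hydroperoxide may decompose on the column. Fallback, setting out from 3 and coming back at 4, by resolution through diastereomeric perketals:
- Commercial (1R,2S)-trans-2-phenylcyclohexanol is acetylated (Ac2O, pyridine) to (1R,2S)-2-phenylcyclohexyl acetate F9.
- Methylenation with the Tebbe reagent Cp2Ti(μ-Cl)(μ-CH2)AlMe2 (THF/toluene, −40 °C → rt) gives (1R,2S)-2-phenylcyclohexyl prop-1-en-2-yl ether F10.
- Addition of 3 to F10 (pyridinium p-toluenesulfonate, CH2Cl2) gives two diastereomeric perketals whose ketal carbon carries two methyl groups and is no stereocentre; they are separated on SiO2 or by normal-phase HPLC.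
- The diastereomer methyl (3R)-4-methyl-3-{[2-{[(1R,2S)-2-phenylcyclohexyl]oxy}propan-2-yl]peroxy}pent-4-enoate F11 is hydrolysed with AcOH/THF/H2O at rt to release 4.

**Further compounds**

F1 | step 8 | methyl 2-[(3R)-4-chloro-4,6-dimethyl-6-(10-phenyldecyl)-1,2-dioxan-3-yl]acetate | COC(=O)C[C@H]1OOC(C)(CCCCCCCCCCc2ccccc2)CC1(C)Cl
F2 | step 2 | 4-methylpent-3-en-1-ol | CC(C)=CCCO
F3 | step 2 | tert-butyl(dimethyl)[(4-methylpent-3-en-1-yl)oxy]silane | CC(C)=CCCO[Si](C)(C)C(C)(C)C
F4 | step 2 | rac-tert-butyl[(3-hydroperoxy-4-methylpent-4-en-1-yl)oxy]dimethylsilane | CC(=C)C(OO)CCO[Si](C)(C)C(C)(C)C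
F5 | step 2 | tert-butyl{[(3R)-3-hydroperoxy-4-methylpent-4-en-1-yl]oxy}dimethylsilane | CC(C)(C)[Si](C)(C)OCC[C@@H](OO)C(C)=C
F6 | step 2 | tert-butyl{[(3R)-3-[(2-methoxy-12-phenyldodecan-2-yl)peroxy]-4-methylpent-4-en-1-yl]oxy}dimethylsilane | CC(C)(C)[Si](C)(C)OCC[C@@H](OOC(C)(OC)CCCCCCCCCCc1ccccc1)C(C)=C
F7 | step 2 | (3R)-3-[(2-methoxy-12-phenyldodecan-2-yl)peroxy]-4-methylpent-4-en-1-ol | OCC[C@@H](OOC(C)(OC)CCCCCCCCCCc1ccccc1)C(C)=C
F8 | step 2 | (3R)-3-[(2-methoxy-12-phenyldodecan-2-yl)peroxy]-4-methylpent-4-enoic acid | OC(=O)C[C@@H](OOC(C)(OC)CCCCCCCCCCc1ccccc1)C(C)=C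
F9 | step 3 | (1R,2S)-2-phenylcyclohexyl acetate | CC(=O)O[C@@H]1CCCC[C@H]1c1ccccc1
F10 | step 3 | (1R,2S)-2-phenylcyclohexyl prop-1-en-2-yl ether | C=C(C)O[C@@H]1CCCC[C@H]1c1ccccc1
F11 | step 3 | methyl (3R)-4-methyl-3-{[2-{[(1R,2S)-2-phenylcyclohexyl]oxy}propan-2-yl]peroxy}pent-4-enoate | COC(=O)C[C@@H](OOC(C)(C)O[C@@H]1CCCC[C@H]1c1ccccc1)C(C)=C
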